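(The runs were generated by integration from invented constants.)

**Amounts charged.** The flask holds 0.20 M of E, 0.200 mM of the free proton J and 0.0200 M of Q. The noon run has the same J and Q charges, so I reckon from that run.

| setting | dusk | noon | dawn | flask |
|---|---|---|---|---|
| E | 0.10 M | 0.15 M | 0.20 M | 0.20 M |
| J | 0.20 mM | 0.20 mM | 0.20 mM | 0.200 mM |
| Q | 0.020 M | 0.020 M | 0.030 M | 0.0200 M |
| remark | run made earlier | run made earlier | run made earlier |  |
| time |  |  |  | 1.0 h |

| run | time / min | E / % | G / % |
|---|---|---|---|
| dusk | 6.00 | 67 | 11 |
| dusk | 12.0 | 49 | 19 |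
| dusk | 30.0 | 21 | 33 |
| dusk | 80.0 | 6 | 47 |
| noon | 10.0 | 57 | 18 |
| noon | 25.0 | 31 | 32 |
| noon | 50.0 | 9 | 42 |
| noon | 80.0 | 6 | 49 |
| dawn | 10.0 | 55 | 14 |
| dawn | 25.0 | 29 | 29 |
| dawn | 50.0 | 7 | 42 |
| dawn | 80.0 | 3 | 48 |

(standard deviation of a reading: 1.5 percentage points)

- J is the free proton; pH is minus the decimal logarithm of its molar concentration
- what has gone from E into another species counts as reacted, even if it can come back

- part of the E that has reacted at 1.0 h
- pH of the solution at 1.0 h

**Main step.** First I treat E as lost in a single first-order step. The noon reading of 31% at 25.0 min gives k = 0.0468 min⁻¹, where k, the apparent pseudo-first-order constant, is the natural logarithm of charged E over remaining E, divided by the time. Over 1.0 h this leaves 6.02% of E, so 94.0% has reacted.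

**Slower tail.** Next I add the late readings. At 80.0 min this k leaves 2.37%, but the noon run reads more than that, 6%. Interpolating the logarithm of E between the last two readings gives 7.86% left at 1.0 h in the noon run and 5.28% in the dawn run. These stand on either side of my figure, so I keep it.

**Unseen forms.** At 80.0 min the noon run shows E and G summing to 55.0%. The rest sits in unseen forms and counts as reacted, so the number stays. No run reads J, and the charged J corresponds to pH 3.7.

**The forecast.** It gives 93% reacted (89% to 96.5%), less than my reckoning, and pH 3.7 (3.5 to 3.9), since the steady kinetics “suggest J stays about constant”.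

**Flask result.** The flask gives 92.9% reacted and pH 3.36, with J at 218% of its charge at 1.00 h. Both forecast numbers stand within the margins asked, though the flask's pH lies lower than the forecast's low end of 3.5.

    E + J → D + J + G (k = 62.0 L mol⁻¹ min⁻¹)
    D ⇌ X + J, settled at all times (K = 5.00 × 10⁻⁶ M)
    E → D + G (k = 0.00860 min⁻¹)
    E + Q → Z (k = 2.00 L mol⁻¹ min⁻¹)
    E + D ⇌ L, settled at all times (K = 250 L mol⁻¹)

**Earlier reading.** Over 1.0 h the flask's own k is 0.0441 min⁻¹, lower than the carried value. For the same flask read at 15 min, the carried k reckons 49.6% of E left. That reading has a k of 0.0511 min⁻¹, higher than the carried value: E stands at 46.5%, 53.5% has reacted, and Q is down to 1.72% of its charge.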